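**Retrosynthetic overview** (ring carbons: C1 = CHOH, C2 = CMe2, C3 = CH bearing the side chain, C4 = C(OH)Me, C5, C6)
1. The coumarin ether is made last (Mitsunobu with umbelliferone) on a primary alcohol unmasked from the vinyl group of (R)-linalool, which also supplies the side-chain carbinol centre.
2. The C4 carbinol comes from equatorial methyl addition to a C4 ketone, and the axial C1 alcohol from bulky-hydride reduction of a C1 ketone. The two carbonyls never coexist because C4 is carried as C–NO2.
3. The only ring, the cyclohexane, is made in one operation from a nitroalkene and isopropyl vinyl ketone. The C2–C3 bond forms by enamine addition to the nitroalkene (an α-carbonyl cation equivalent) and the C4–C5 bond by conjugate addition of the nitronate (a masked acyl anion); this sets C3.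
4. The nitroalkene comes from ozonolysis of linalyl acetate followed by Henry reaction and dehydration with nitromethane.

**Assumptions**
- (R)-(−)-linalool of ≥98% ee is used.
- cat-A is 1-[(1R,2R)-2-aminocyclohexyl]-3-[(2S)-1-[benzyl(methyl)amino]-3,3-dimethyl-1-oxobutan-2-yl]thiourea or its mirror image; the antipode is taken that directs attack to the Si face of C6 of nitroalkene 7. Which antipode does this has not been established and must be found by experiment.
- 11 and 12 are drawn as the trans (equatorial NO2) isomers; the C4 epimers converge at 14.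

Step 1
Reactants: 1 (R)-(−)-linalool
Product: 2 (3R)-3,7-dimethylocta-1,6-dien-3-yl acetate
Conditions: Ac2O, Et3N, DMAP (10 mol %), CH2Cl2, rt to 40 °C
Reagents that add atoms: acetic anhydride, CC(=O)OC(C)=O
Why: DMAP-catalysed acyl transfer esterifies the tertiary alcohol without touching the stereocentre; the acetate blocks oxa-Michael closure onto the later nitroalkene and is removed without a separate step in step 8.

Step 2
Reactants: 2 (3R)-3,7-dimethylocta-1,6-dien-3-yl acetate
Product: 3 (3R)-3-methyl-6-oxohex-1-en-3-yl acetate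
Conditions: O3 (1.0 equiv, Sudan Red 7B end point), CH2Cl2, −78 °C; then Me2S, −78 °C to rt
Reagents that add atoms: ozone, [O-][O+]=O
Why: Ozonolysis (Criegee) is selective for the electron-rich trisubstituted alkene over the hindered, acetoxy-deactivated vinyl group, so one equivalent of ozone cleaves only the former.

Step 3
Reactants: 3 (3R)-3-methyl-6-oxohex-1-en-3-yl acetate; 4 nitromethane
Product: 7 (3R,6E)-3-methyl-7-nitrohepta-1,6-dien-3-yl acetate, via nitroaldol 5 (not isolated), via mesylate 6 (not isolated)
Conditions: MeNO2 (10 equiv), 1,1,3,3-tetramethylguanidine (10 mol %), THF, 0 °C; concentrate; MsCl, Et3N, CH2Cl2, −20 to 0 °C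
Reagents that add atoms: none
Why: Henry (nitroaldol) addition followed by mesylation and E1cB elimination gives the conjugated nitroalkene, the E isomer being strongly favoured thermodynamically.

Step 4
Reactants: 8 4-methylpent-1-en-3-ol (racemic)
Product: 9 4-methylpent-1-en-3-one (isopropyl vinyl ketone)
Conditions: IBX, EtOAc, 75 °C; filter, distil
Reagents that add atoms: none
Why: IBX oxidation of a secondary allylic alcohol gives the volatile vinyl ketone cleanly, and the insoluble iodine by-product is filtered off.

Step 5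
Reactants: 7 (3R,6E)-3-methyl-7-nitrohepta-1,6-dien-3-yl acetate; 9 4-methylpent-1-en-3-one
Product: 11 (3R)-5-[(1R,6R)-2,2-dimethyl-6-nitro-3-oxocyclohexyl]-3-methylpent-1-en-3-yl acetate, via open-chain nitro enone 10 (not isolated)
Conditions: cat-A (20 mol %), PhCO2H (20 mol %), 9 (1.3 equiv, added over 6 h), toluene, 23 °C, 48 h
Reagents that add atoms: none
Why: Proposed new method: the primary amine of cat-A condenses with 9, whose only enolisable position is the isopropyl C–H, to give a cross-conjugated 2-aminodiene; its fully substituted carbon adds to the thiourea-bound nitroalkene 7 (acting as an α-carbonyl cation equivalent) on the Si face of C6, creating the quaternary carbon and the 3R ring centre under catalyst control, and the nitronate so formed, a masked acyl anion, closes the ring by 6-endo conjugate addition to the vinyl iminium ion, joining the future C4 carbonyl carbon to the enone β-carbon before hydrolysis frees the catalyst; the closest known chemistry is the amine-catalysed formal [4+2] (double Michael) reaction of enones with nitroalkenes to 4-nitrocyclohexanones and the primary-amine–thiourea addition of α,α-disubstituted aldehydes to nitroalkenes, the new element being the hindered isopropyl donor.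

Step 6
Reactants: 11 (3R)-5-[(1R,6R)-2,2-dimethyl-6-nitro-3-oxocyclohexyl]-3-methylpent-1-en-3-yl acetate
Product: 12 (3R)-5-[(1R,3S,6R)-3-hydroxy-2,2-dimethyl-6-nitrocyclohexyl]-3-methylpent-1-en-3-yl acetate
Conditions: LiBH(s-Bu)3 (L-Selectride, 2.2 equiv), THF, −78 °C; then H2O
Reagents that add atoms: none
Why: Bulky-hydride reduction of the 2,2-dimethylcyclohexanone proceeds by equatorial attack (as with 4,4-dimethyl-3-keto triterpenoids) and gives the axial 1S alcohol trans to the equatorial side chain; the nitro group is at most deprotonated and returns on quench.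

Step 7
Reactants: 12 (3R)-5-[(1R,3S,6R)-3-hydroxy-2,2-dimethyl-6-nitrocyclohexyl]-3-methylpent-1-en-3-yl acetate
Product: 14 (3R)-5-[(1R,3S)-3-hydroxy-2,2-dimethyl-6-oxocyclohexyl]-3-methylpent-1-en-3-yl acetate, via sodium nitronate 13 (not isolated)
Conditions: NaOH (1.1 equiv), MeOH, 0 °C; then KHSO5 (as Oxone, 2KHSO5·KHSO4·K2SO4), aqueous Na2HPO4 buffer, 0 °C to rt
Reagents that add atoms: potassium peroxymonosulfate, [K+].[O-]S(=O)(=O)OO
Why: Oxidative Nef reaction of the secondary nitronate unmasks the C4 ketone under buffered conditions; the adjacent C3–H is not acidic until the ketone exists, and the medium is then near neutral, so the C3 centre is kept.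

Step 8
Reactants: 14 (3R)-5-[(1R,3S)-3-hydroxy-2,2-dimethyl-6-oxocyclohexyl]-3-methylpent-1-en-3-yl acetate
Product: 15 (1S,2R,4S)-2-[(3R)-3-hydroxy-3-methylpent-4-en-1-yl]-1,3,3-trimethylcyclohexane-1,4-diol
Conditions: MeLi (6 equiv), THF/Et2O, −78 to 0 °C; then H2O
Reagents that add atoms: methyllithium, [Li]C
Why: In this 1,2-addition of an organolithium the axial face of the ketone is blocked by the syn-axial methyl of the neighbouring CMe2 (as in 3,3,5-trimethylcyclohexanone), so methyl enters equatorially and the new tertiary OH is axial and cis to the side chain (1S); excess reagent also cleaves the tertiary acetate.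

Step 9
Reactants: 15 (1S,2R,4S)-2-[(3R)-3-hydroxy-3-methylpent-4-en-1-yl]-1,3,3-trimethylcyclohexane-1,4-diol
Product: 17 (1S,2R,4S)-2-[(3R)-3,5-dihydroxy-3-methylpentyl]-1,3,3-trimethylcyclohexane-1,4-diol, via B-alkyl-9-BBN adduct 16 (not isolated)
Conditions: 9-borabicyclo[3.3.1]nonane (9-BBN, 4 equiv), THF, 0 °C to rt; then NaOH, H2O2, 0 °C to rt
Reagents that add atoms: hydrogen peroxide, OO
Why: Brown hydroboration–oxidation with 9-BBN places boron only on the terminal carbon of the monosubstituted alkene, and oxidation gives the primary alcohol without affecting any stereocentre.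

Step 10
Reactants: 17 (1S,2R,4S)-2-[(3R)-3,5-dihydroxy-3-methylpentyl]-1,3,3-trimethylcyclohexane-1,4-diol; 18 umbelliferone (7-hydroxy-2H-chromen-2-one)
Product: 19 7-{[(3R)-5-[(1R,3S,6S)-3,6-dihydroxy-2,2,6-trimethylcyclohexyl]-3-hydroxy-3-methylpentyl]oxy}-2H-chromen-2-one (target)
Conditions: PPh3, DIAD, THF, 0 °C to rt
Reagents that add atoms: none
Why: Mitsunobu etherification with the acidic phenol (pKa about 7.8) occurs only at the primary alcohol, since the two tertiary and the axial neopentyl secondary hydroxyls do not form reactive oxyphosphonium ions; the base-, hydride- and organolithium-sensitive coumarin is therefore introduced last.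

**Compound list**
1 | (R)-(−)-linalool | C=C[C@](C)(O)CCC=C(C)C | starting material
2 | (3R)-3,7-dimethylocta-1,6-dien-3-yl acetate | C=C[C@](C)(OC(C)=O)CCC=C(C)C | intermediate
3 | (3R)-3-methyl-6-oxohex-1-en-3-yl acetate | C=C[C@](C)(OC(C)=O)CCC=O | intermediate
4 | nitromethane | C[N+](=O)[O-] | starting material
5 | (3R,6RS)-6-hydroxy-3-methyl-7-nitrohept-1-en-3-yl acetate (both carbinol epimers) | C=C[C@](C)(OC(C)=O)CCC(O)C[N+](=O)[O-] | intermediate
6 | (3R,6RS)-3-methyl-6-(methylsulfonyloxy)-7-nitrohept-1-en-3-yl acetate | C=C[C@](C)(OC(C)=O)CCC(OS(C)(=O)=O)C[N+](=O)[O-] | intermediate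
7 | (3R,6E)-3-methyl-7-nitrohepta-1,6-dien-3-yl acetate | C=C[C@](C)(OC(C)=O)CC/C=C/[N+](=O)[O-] | intermediate
8 | 4-methylpent-1-en-3-ol (racemic) | C=CC(O)C(C)C | starting material
9 | 4-methylpent-1-en-3-one | C=CC(=O)C(C)C | intermediate
10 | (3R,6R)-3,7,7-trimethyl-6-(nitromethyl)-8-oxodeca-1,9-dien-3-yl acetate | C=CC(=O)C(C)(C)[C@@H](CC[C@@](C)(OC(C)=O)C=C)C[N+](=O)[O-] | intermediate
11 | (3R)-5-[(1R,6R)-2,2-dimethyl-6-nitro-3-oxocyclohexyl]-3-methylpent-1-en-3-yl acetate | CC1(C)[C@@H](CC[C@@](C)(OC(C)=O)C=C)[C@H]([N+](=O)[O-])CCC1=O | intermediate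
12 | (3R)-5-[(1R,3S,6R)-3-hydroxy-2,2-dimethyl-6-nitrocyclohexyl]-3-methylpent-1-en-3-yl acetate | CC1(C)[C@@H](CC[C@@](C)(OC(C)=O)C=C)[C@H]([N+](=O)[O-])CC[C@@H]1O | intermediate
13 | sodium nitronate of 12 | CC1(C)[C@@H](CC[C@@](C)(OC(C)=O)C=C)C(=[N+]([O-])[O-])CC[C@@H]1O.[Na+] | intermediate
14 | (3R)-5-[(1R,3S)-3-hydroxy-2,2-dimethyl-6-oxocyclohexyl]-3-methylpent-1-en-3-yl acetate | CC1(C)[C@@H](CC[C@@](C)(OC(C)=O)C=C)C(=O)CC[C@@H]1O | intermediate
15 | (1S,2R,4S)-2-[(3R)-3-hydroxy-3-methylpent-4-en-1-yl]-1,3,3-trimethylcyclohexane-1,4-diol | CC1(C)[C@@H](CC[C@@](C)(O)C=C)[C@@](C)(O)CC[C@@H]1O | intermediate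
16 | B-alkyl-9-borabicyclo[3.3.1]nonane adduct of 15 | CC1(C)[C@@H](CC[C@@](C)(O)CCB2C3CCCC2CCC3)[C@@](C)(O)CC[C@@H]1O | intermediate
17 | (1S,2R,4S)-2-[(3R)-3,5-dihydroxy-3-methylpentyl]-1,3,3-trimethylcyclohexane-1,4-diol | CC1(C)[C@@H](CC[C@@](C)(O)CCO)[C@@](C)(O)CC[C@@H]1O | intermediate
18 | umbelliferone (7-hydroxy-2H-chromen-2-one) | Oc1ccc2ccc(=O)oc2c1 | starting material
19 | 7-{[(3R)-5-[(1R,3S,6S)-3,6-dihydroxy-2,2,6-trimethylcyclohexyl]-3-hydroxy-3-methylpentyl]oxy}-2H-chromen-2-one | CC1(C)[C@@H](CC[C@@](C)(O)CCOc2ccc3ccc(=O)oc3c2)[C@@](C)(O)CC[C@@H]1O | target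

**Step count**
Total: 10 steps. Longest linear sequence: 9 steps (1, 2, 3, 5, 6, 7, 8, 9, 10).

**Three steps most likely to fail, with fallbacks**

Step 5 (annulation). The hindered isopropyl enamine may form too slowly, or the ee may be poor. The fallback sets out from 7 and splits the ring formation into separate bond-forming events. Isobutyraldehyde is added to 7 with the same cat-A (an established quaternary-centre-forming nitro-Michael reaction) to give the nitro aldehyde F1. CH2=CHMgBr with CeCl3 at −78 °C then gives the allylic alcohol F2. Dess–Martin oxidation gives the enone 10, which is closed with catalytic DBU by nitronate conjugate addition. The route is rejoined at 11.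

Step 7 (Nef). The oxidation may stall, or the C3 centre next to the new ketone may epimerise. The fallback sets out from 12 and removes nitrogen by a redox-transamination sequence instead. Zn in aqueous HCl/EtOH reduces the nitro group to the amine F3. Oxidative deamination with 3,5-di-tert-butyl-1,2-benzoquinone followed by mild acid hydrolysis then gives the ketone. The route is rejoined at 14.

Step 8 (methyl addition). Enolisation of the hindered ketone may outrun addition. The fallback sets out from 14 and builds the carbinol through an epoxide. Dimethylsulfoxonium methylide (from Me3S(O)I and NaH in DMSO) transfers CH2 equatorially to give the spiro-epoxide F4 with the oxygen axial. LiAlH4 then opens the epoxide at CH2 and removes the acetate. The route is rejoined at 15.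

**Further compounds**
F1 | step 5 | (3R,6R)-3,7,7-trimethyl-6-(nitromethyl)-8-oxooct-1-en-3-yl acetate | O=CC(C)(C)[C@@H](CC[C@@](C)(OC(C)=O)C=C)C[N+](=O)[O-]
F2 | step 5 | (3R,6R,8RS)-8-hydroxy-3,7,7-trimethyl-6-(nitromethyl)deca-1,9-dien-3-yl acetate | C=CC(O)C(C)(C)[C@@H](CC[C@@](C)(OC(C)=O)C=C)C[N+](=O)[O-]
F3 | step 7 | (3R)-5-[(1R,3S,6R)-6-amino-3-hydroxy-2,2-dimethylcyclohexyl]-3-methylpent-1-en-3-yl acetate | CC1(C)[C@@H](CC[C@@](C)(OC(C)=O)C=C)[C@H](N)CC[C@@H]1O
F4 | step 8 | (3R)-5-[(3S,4R,6S)-6-hydroxy-5,5-dimethyl-1-oxaspiro[2.5]octan-4-yl]-3-methylpent-1-en-3-yl acetate | CC1(C)[C@@H](CC[C@@](C)(OC(C)=O)C=C)[C@@]2(OC2)CC[C@@H]1O
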